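- You cannot charge free E: what you weigh in may pair to D, the off-cycle form, and no reading of J shows you that split directly. You can still bracket it, from the two runs made so far.

| flask | J | Z | E | remark | time |
|---|---|---|---|---|---|
| gamma | 0.12 M | 2 equiv | 1.6 mol% | run made earlier |  |
| alpha | 0.12 M | 2 equiv | 12 mol% | run made earlier |  |
| birch | 0.50 M | 2.00 equiv | 5 mol% |  | 25 h |
| alder | 0.12 M | 2.00 equiv | 5 mol% |  | 25 h |
| cedar | 0.030 M | 0.660 equiv | 1.2 mol% |  | 25 h |
| ash | 0.040 M | 8.00 equiv | 5 mol% |  | 25 h |
| oak | 0.080 M | 6.00 equiv | 10 mol% |  | 25 h |

| run | time / h | L / % | J / % |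
|---|---|---|---|
| gamma | 4.00 | 0 | 97.3 |
| gamma | 8.00 | 0 | 94.2 |
| gamma | 10.0 | 0 | 94.1 |
| gamma | 15.0 | 0.2 | 90.3 |
| gamma | 20.0 | 0.9 | 88.0 |
| gamma | 25.0 | 1.5 | 84.7 |
| alpha | 1.33 | 0.5 | 96.7 |
| alpha | 4.00 | 0.2 | 92.0 |
| alpha | 8.00 | 1.9 | 85.5 |
| alpha | 10.0 | 1.3 | 81.9 |
| alpha | 15.0 | 4.6 | 74.9 |
| alpha | 20.0 | 6.9 | 67.2 |
| alpha | 25.0 | 10.3 | 61.6 |

(scatter of a reading: 0.5 percentage points)

- candidate steps: J + E -> E + Q; Z + E + Q -> E + L; 2 E <-> D

1. the flasks by amount of L, in percent of the J charged, highest first, at 25 h (birch / alder / cedar / ash / oak)
2. the amount of L, in percent of the J charged of the flask you put first, at 25 h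
3. the amount of L, in percent of the J charged of the flask you put last, at 25 h

- Take the loss of J as pseudo-first-order and compare gamma with alpha by the logarithm of J's remaining fraction at their last readings. Alpha had 7.50 times gamma's catalyst.
- Now take two extreme flasks. If the catalyst stays single as E, the first step follows the charge, and that logarithm grows by the same 7.50. If it sits paired as D, E² follows the charge, so the growth is the square root, 2.74.
- The readings give 2.92, less than the first extreme and a little more than the second. Gamma and alpha therefore lie nearer the paired end than the single one.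
- Call the power that links this logarithm, at a fixed time, to the catalyst charge per litre the catalyst order, or apparent order in catalyst; gamma's and alpha's last J readings put it at 0.531.
- My own reckoning scales from gamma: birch's logarithm of J is gamma's times the catalyst ratio to that power, which leaves a J fraction of 52.2%.
- While Q is young, L grows as the product of both steps, and each step carries E. So I scale alpha's L by the ratio of Z per litre and by the catalyst ratio to the power 1.06. For gamma this gives 1.21% against a reading of 1.5%, with scatter 0.5 percentage points.
- The same rule gives birch 77.1%, oak 11.0%, alder 4.06%, ash 1.68% and cedar 0.0168%.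
- Birch's figure is more than the 47.8% of J reckoned lost, so Q is not young there. I commit to that order, with birch's L under that loss.
- The forecast said birch > oak > alder > ash > cedar, with 34% first and 0.03% last, holding that “the catalyst sits mostly as D”; that is my order, and its last figure is more than my 0.0168%.
- The flasks give birch > oak > alder > ash > cedar, with 34.3% first and 0.0174% last.

    J + E → E + Q (k = 0.00436 L mol⁻¹ s⁻¹)
    Z + E + Q → E + L (k = 0.0203 L² mol⁻² s⁻¹)
    2 E ⇌ D, settled at all times (K = 4020 L mol⁻¹)

- Birch ran the first step throughout, its J at 71.6% after 12.5 h and 51.3% after 25.0 h where the catalyst order gave 52.2%, while Q stood at 14.2% and then 14.4% and the second step carried L from 14.2% to 34.3%, with 82.9% of its own charge of Z there and D at 93.2% of the catalyst. Cedar, with D at 56.0% of its catalyst, had J at 94.0% after 25.0 h against 93.4% from the order, Q at 6.01%, and the reckoned 0.0168% stood against an L of 0.0174%.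

The earlier runs and the new flask are simulated with made-up constants, noise included.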